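# Garcinisidone E by chromium carbene benzannulation: synthesis design

## The problem

Garcinisidone E (24) is a depsidone. Two benzene rings are joined by a diaryl ether oxygen and by an ester, so that a seven-membered dioxepinone (ring C) lies between a hexasubstituted ring A and a pentasubstituted ring B. Ring A carries, in order, the lactone carbonyl carbon, OH, prenyl, OH, prenyl and the ether oxygen. Ring B carries the lactone oxygen, the ether oxygen, one hydrogen, a free OH and a fused 2,2-dimethyl-2H-pyran, whose oxygen is beside the free OH and whose C-4 is beside the lactone oxygen.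

The target has no stereocentre, so the task is purely regiochemical: eleven of twelve aromatic positions must be filled correctly and four ring B oxygens told apart. The sensitive groups are:
- the two prenyl groups ortho to phenols, which cyclise to chromans in acid;
- the chromene double bond, which is attacked by acid, electrophiles and oxidants;
- the aryl ester, which alkoxides open, the seco methyl ester being favoured over the lactone;
- the electron-rich ring B, a hydroquinone monoester.

The feature that opens the key step is the oxygen pattern of ring B. The lactone oxygen and the free OH are para, the ether oxygen is ortho to the former, and the pyran is fused along the bond beside the latter. This is the 4-alkoxyphenol that an alkenyl(alkoxy)carbene chromium complex, a terminal alkyne and CO assemble. The CO carbon becomes the lactone-oxygen carbon, the alkyne carbons become the ether-bearing carbon and the C–H, the carbene carbon becomes the free-OH carbon, and the enol ether carbons of a dihydropyran become the pyran-fused edge.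

## Retrosynthesis

**24 to 23.** The two ring A O–CH2OMe bonds are cut last. Methoxymethyl chloride is a hard electrophile that alkylates the phloroglucinol at oxygen, not carbon, and the acetals survive base, organolithium, the carbene step and the cerium oxidation. The price is one mildly acidic step on the finished skeleton, which must be gentle enough to spare the prenyl phenols and the chromene.

**23 to 21.** The C-3/C-4 double bond of the pyran is traced back to a C-4 silyl ether. A 2H-pyranyl carbene would ring-open, and a chromene would not pass the oxidation cleanly. A C-4 oxygen comes free of charge from the commercial dihydropyranone 1. The forward step is desilylation and dehydration of a benzylic alcohol, which erases the only stereocentre, so racemic material suffices.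

**21 to 20 and 19.** The lactone acyl–oxygen bond is cut, not the diaryl ether; an Ullmann coupling between two fully flanked partners is the weak step of classical depsidone syntheses. In hydroquinone acid 20 only the hydroxyl ortho to the ether can reach the carboxyl; the para hydroxyl stays free, as in the target. The closure is run on the free acid with a carbodiimide, because exchange of a phenoxide with a methyl ester is thermodynamically uphill. Hydroquinone 20 is air-sensitive and is made from quinone 19 just before use.

**19 to 18 and 17.** These are functional-group changes. The benzannulation leaves a methyl ether on the carbon that must end as the free OH; oxidative demethylation to the quinone removes it without Lewis acids that would destroy the prenyl groups. The flanked methyl ester of 17 cannot be saponified at a useful rate, but a thiolate cleaves it at the methyl carbon to give acid 18. This is done before the oxidation, while the molecule is still a robust phenol.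

**17 to 7 and 15 (key disconnection).** Three C–C bonds of ring B are cut: carbene carbon to alkyne CH, alkyne C(OAr) to CO, and CO to C-5 of the dihydropyran. Against building ring B first and etherifying afterwards, this cut installs the ether oxygen with the ring and fixes all five substituents in one operation. The precursors are a four-step carbene (7) and a ring A alkyne (15) that already holds every ring A substituent. The forward reaction must place the aryloxy group next to the CO-derived carbon and must favour CO insertion over other fates of the intermediate carbene.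

**15 to 14, 12, 11, 10, 8 and 9.** The alkynyl ether is made from a phenol by the dichlorovinyl ether route, which needs butyllithium in the presence of a benzoate ester. The order of operations answers this. Only the 4-hydroxyl of diprenyl ester 10 is protected (11), and one of the two equivalent chelated hydroxyls is vinylated (12). The other is left free, so that during the organolithium step it is a lithium phenoxide chelated to the ester and deactivates it. It is capped only afterwards (14 to 15). The prenyl groups come from direct C-alkylation of methyl 2,4,6-trihydroxybenzoate (8) with prenyl bromide (9).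

**7 to 3 and 4, then 2 and 1.** The carbene carbon–C-6 bond and the O–methyl bond are cut (Fischer synthesis from vinyllithium, Cr(CO)6 (4) and an oxonium salt). Silyl ether 3 comes from 1 by 1,2-reduction to 2 and silylation. Triisopropylsilyl is chosen over a methyl-bearing silyl group because the latter can be lithiated at Si–CH3 by t-BuLi.

## Roads not taken

**Alternative 1:** The two aryl–CH2 bonds of the ring A side chains are cut. A depsidone with both ring A hydroxyls as allyl ethers and both ring A carbons free, A1, is heated, and a double aromatic Claisen shift gives the diallyl depsidone A2 with both hydroxyls free. The regiochemistry takes care of itself: if the first allyl group takes the carbon between the two oxygens, the second reaches the remaining carbon by the para route.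
- Merits: it avoids the inefficient C-prenylation of a phloroglucinol (step 4 here), is thermal and reagent-free, and needs no ring A protecting groups at the end.
- Weak points: A2 is not the target. Each allyl group must still become prenyl by cross-metathesis next to the chromene double bond and three free phenols, and prenyl ethers cannot be used directly because the shift would deliver the reversed 1,1-dimethylallyl group. The cut also leaves the hard part of A1 untouched: the tetraoxygenated ring B, the diaryl ether and the lactone.
- Comparison: this road is better for the side chains. The chosen plan sets against it that the prenyl groups are present from the first step, that no late olefin chemistry is needed, and that its key step solves ring B, which Alternative 1 does not address.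

**Alternative 2:** The lactone oxygen is taken out, cutting the acyl–oxygen and oxygen–ring B bonds. This leads to pyranoxanthone A3 (ring A hydroxyls as allyl carbonates, ring B hydroxyl as allyl ether). In the forward step the xanthone carbonyl, activated by a silyl triflate, adds a silyl peroxide and the ring B aryl group migrates to oxygen (Baeyer–Villiger-type ring expansion) to give the protected depsidone A4.
- Merits: it is by far the shortest road, follows the likely biogenesis, and prenylated pyranoxanthones are accessible by established xanthone chemistry.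
- Weak points: a xanthone carbonyl is a doubly vinylogous ester and a very poor electrophile. The migration must choose ring B over ring A, which is the reason for the carbonates. The peroxide and Lewis acid meet five C=C bonds (two prenyl, the chromene, the allyl groups). No oxygen insertion of this kind is known on a xanthone.
- Comparison: in step count this road is clearly better. The chosen plan sets against it that every elementary event of its new step is known chemistry, that the regiochemistry is backed by two independent effects, and that a fallback through known reactions exists. A failed insertion on A3 leaves nothing to fall back on.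

**Alternative 3:** Two C–C bonds of ring A are cut, giving the 2,4-diprenyl 1-methoxy-1,3-bis(trimethylsilyloxy)butadiene A5 and the ring B aryloxypropiolate A6. Cycloaddition (or Michael addition and Claisen-type closure) and loss of the methoxy group would give diaryl ether ester A7, with the complete ring A and free ring A hydroxyls.
- Merits: ring A is built with all six substituents in one step, without phloroglucinol prenylation and without ring A protecting groups, and the ester lands beside the ether oxygen by construction.
- Weak points: the acceptor carbon of A6 carries the aryloxy donor and is deactivated, while A5 is substituted at both reacting ends, so a hindered diene meets a poor acceptor at temperatures where silyl dienes decompose. A6 itself requires an aryl ynol ether and a fully differentiated tetraoxygenated ring B made by other means.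
- Comparison: for ring A this road is more convergent than steps 4 to 8 here. The chosen plan sets against it an electronically matched key pairing (electron-rich alkyne, electrophilic carbene) and the fact that the ring it builds is ring B, the ring with the harder oxygen pattern.

Key step: step 9

## Route

Assumption (chemistry): 1 is taken as a purchasable building block, and all compounds with an oxygen at C-4 of the pyran (2, 3, 5–7, 16–22) are carried as racemates, because this centre is removed in step 13.

Step 1
Reactants: 1 2,2-dimethyl-2,3-dihydro-4H-pyran-4-one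
Product: 2 rac-2,2-dimethyl-3,4-dihydro-2H-pyran-4-ol
Conditions: NaBH4, CeCl3·7H2O, MeOH, −78 → 0 °C; used crude
Reagents that add atoms: none
Why: Luche reduction: CeCl3-promoted 1,2-hydride delivery to the vinylogous ester carbonyl should give the allylic alcohol without conjugate reduction; the new C-4 centre is formed as a racemate, which is acceptable because it is erased in step 13.

Step 2
Reactants: 2 rac-2,2-dimethyl-3,4-dihydro-2H-pyran-4-ol
Product: 3 rac-[(2,2-dimethyl-3,4-dihydro-2H-pyran-4-yl)oxy]triisopropylsilane
Conditions: i-Pr3SiOSO2CF3, 2,6-lutidine, CH2Cl2, −78 → 0 °C; NaHCO3 wash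
Reagents that add atoms: triisopropylsilyl trifluoromethanesulfonate, CC(C)[Si](OS(=O)(=O)C(F)(F)F)(C(C)C)C(C)C
Why: Silyl triflate silylation of a secondary allylic alcohol under lutidine buffering should leave the acid-labile enol ether intact; the triisopropylsilyl group has no Si–CH3 protons that could be lithiated in step 3.

Step 3
Reactants: 3 rac-[(2,2-dimethyl-3,4-dihydro-2H-pyran-4-yl)oxy]triisopropylsilane; 4 Cr(CO)6
Product: 7 rac-pentacarbonyl{methoxy[2,2-dimethyl-4-(triisopropylsilyloxy)-3,4-dihydro-2H-pyran-6-yl]carbene}chromium, via vinyllithium 5 (not isolated), via lithium acylchromate 6 (not isolated)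
Conditions: t-BuLi (1.3 equiv), THF/pentane, −78 → 0 °C; Cr(CO)6, Et2O, 0 °C → rt; Me3OBF4, CH2Cl2, 0 °C; argon
Reagents that add atoms: trimethyloxonium tetrafluoroborate, C[O+](C)C.F[B-](F)(F)F
Why: Fischer carbene synthesis: lithiation of the enol ether at the α-alkoxyvinyl C-6 position (as in C-1 lithiation of silylated glycals), addition of the vinyllithium to a CO ligand and O-methylation of the acylchromate by the oxonium salt; no stereocentre is touched.

Step 4
Reactants: 8 methyl 2,4,6-trihydroxybenzoate; 9 prenyl bromide (1-bromo-3-methylbut-2-ene)
Product: 10 methyl 2,4,6-trihydroxy-3,5-bis(3-methylbut-2-en-1-yl)benzoate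
Conditions: 9 (2.1 equiv), 10% aq. KOH, 0 °C → rt; acidify, chromatography
Reagents that add atoms: none
Why: C-alkylation of the phloroglucinol polyanion in water, where hydrogen-bonded phenoxide oxygens leave carbon as the nucleophilic site, is the classical route to diprenyl acylphloroglucinols; the two free ring carbons are the only positions for aromatic substitution.

Step 5
Reactants: 10 methyl 2,4,6-trihydroxy-3,5-bis(3-methylbut-2-en-1-yl)benzoate
Product: 11 methyl 2,6-dihydroxy-4-(methoxymethoxy)-3,5-bis(3-methylbut-2-en-1-yl)benzoate
Conditions: MOMCl (1.05 equiv), i-Pr2NEt (1.2 equiv), CH2Cl2, 0 °C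
Reagents that add atoms: chloromethyl methyl ether, COCCl
Why: Williamson-type acetal formation with a hard electrophile goes to oxygen, and the 4-hydroxyl, the most acidic and the only one not chelated to the ester, should react first.

Step 6
Reactants: 11 methyl 2,6-dihydroxy-4-(methoxymethoxy)-3,5-bis(3-methylbut-2-en-1-yl)benzoate
Product: 12 methyl 2-{[(E)-1,2-dichloroethenyl]oxy}-6-hydroxy-4-(methoxymethoxy)-3,5-bis(3-methylbut-2-en-1-yl)benzoate
Conditions: Cl2C=CHCl (1.3 equiv), K2CO3 (1.2 equiv), DMF, 70 °C
Reagents that add atoms: trichloroethylene, ClC=C(Cl)Cl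
Why: Base converts trichloroethylene into dichloroacetylene, to which the phenoxide adds anti to give the (E)-1,2-dichlorovinyl ether; once one of the two equivalent chelated hydroxyls has reacted the other is more tightly chelated and less acidic, so mono-etherification is expected.

Step 7
Reactants: 12 methyl 2-{[(E)-1,2-dichloroethenyl]oxy}-6-hydroxy-4-(methoxymethoxy)-3,5-bis(3-methylbut-2-en-1-yl)benzoate
Product: 14 methyl 2-(ethynyloxy)-6-hydroxy-4-(methoxymethoxy)-3,5-bis(3-methylbut-2-en-1-yl)benzoate, via chloroethynyl ether 13 (not isolated)
Conditions: LiN(SiMe3)2 (1.05 equiv), THF, −78 °C; n-BuLi (2.2 equiv), −78 °C, 30 min; sat. aq. NH4Cl, −78 °C → rt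
Reagents that add atoms: none
Why: Dehydrochlorination to the chloroalkynyl ether, chlorine–lithium exchange and protonation is the standard conversion of dichlorovinyl ethers into terminal alkynyl ethers; the free ortho-hydroxyl is first made into its lithium phenoxide, which turns the doubly flanked ester into a chelated vinylogous carbonate salt and should shield it from butyllithium at −78 °C.

Step 8
Reactants: 14 methyl 2-(ethynyloxy)-6-hydroxy-4-(methoxymethoxy)-3,5-bis(3-methylbut-2-en-1-yl)benzoate
Product: 15 methyl 2-(ethynyloxy)-4,6-bis(methoxymethoxy)-3,5-bis(3-methylbut-2-en-1-yl)benzoate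
Conditions: MOMCl (1.5 equiv), K2CO3 (3 equiv), acetone, 50 °C
Reagents that add atoms: chloromethyl methyl ether, COCCl
Why: O-alkylation of the chelated phenol under carbonate conditions, which the alkynyl ether tolerates; it removes the only acidic proton and internal nucleophile near the alkyne before the metal carbene step.

Step 9
Reactants: 7 rac-pentacarbonyl{methoxy[2,2-dimethyl-4-(triisopropylsilyloxy)-3,4-dihydro-2H-pyran-6-yl]carbene}chromium; 15 methyl 2-(ethynyloxy)-4,6-bis(methoxymethoxy)-3,5-bis(3-methylbut-2-en-1-yl)benzoate
Product: 17 rac-methyl 2-{[5-hydroxy-8-methoxy-2,2-dimethyl-4-(triisopropylsilyloxy)chroman-6-yl]oxy}-4,6-bis(methoxymethoxy)-3,5-bis(3-methylbut-2-en-1-yl)benzoate, via tricarbonylchromium arene complex 16 (not isolated)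
Conditions: 7 (1.3 equiv), THF (0.05 M), 50 °C, argon; then air, Et2O, daylight, rt
Reagents that add atoms: none
Why: Proposed new method: the Dötz benzannulation, known for alkenyl(alkoxy)carbene chromium complexes with terminal alkyl and aryl alkynes, is extended here to an aryl ethynyl ether, the closest known reactions being that benzannulation and the insertion of ynamines and alkoxyalkynes into Fischer carbene complexes. The nucleophilic terminal carbon of 15 should bond to the electrophilic carbene carbon of 7 (alkyne insertion, after loss of one CO or by direct attack), giving a dienylcarbene whose new carbene carbon carries the aryloxy group, and CO insertion then gives a chromium-bound dienylketene. Ring B closes by thermal 6π-electrocyclisation of this ketene onto C-5 of the dihydropyran, and tautomerisation gives the phenol as complex 16, from which air oxidation of the zerovalent chromium sets the arene free. Three C–C bonds are formed: carbene carbon to alkyne CH, alkyne C(OAr) to CO, and CO to pyran C-5. The selectivity needed is regiochemical, aryloxy beside the CO-derived carbon, and the steric rule for terminal alkynes (hydrogen beside the methoxy carbon) and the electronic preference (the oxygen stabilises the new carbene carbon) point the same way. No stereocentre is formed; the C-4 silyloxy centre is a spectator and the planar-chiral diastereomers of 16 converge on decomplexation. An ethereal solvent at about 50 °C is chosen because it favours CO insertion over cyclisation without CO for chromium alkoxycarbenes.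

Step 10
Reactants: 17 rac-methyl 2-{[5-hydroxy-8-methoxy-2,2-dimethyl-4-(triisopropylsilyloxy)chroman-6-yl]oxy}-4,6-bis(methoxymethoxy)-3,5-bis(3-methylbut-2-en-1-yl)benzoate
Product: 18 rac-2-{[5-hydroxy-8-methoxy-2,2-dimethyl-4-(triisopropylsilyloxy)chroman-6-yl]oxy}-4,6-bis(methoxymethoxy)-3,5-bis(3-methylbut-2-en-1-yl)benzoic acid
Conditions: n-PrSLi (6 equiv), HMPA, rt, argon; cold 0.5 M HCl to pH 4
Reagents that add atoms: none
Why: Doubly ortho-substituted methyl benzoates resist attack at the carbonyl but are cleaved by SN2 attack of a thiolate at the methyl carbon; aryl methyl and methoxymethyl ethers, the silyl ether and the prenyl groups should be inert at room temperature.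

Step 11
Reactants: 18 rac-2-{[5-hydroxy-8-methoxy-2,2-dimethyl-4-(triisopropylsilyloxy)chroman-6-yl]oxy}-4,6-bis(methoxymethoxy)-3,5-bis(3-methylbut-2-en-1-yl)benzoic acid
Product: 19 rac-2-{[2,2-dimethyl-5,8-dioxo-4-(triisopropylsilyloxy)-3,4,5,8-tetrahydro-2H-chromen-6-yl]oxy}-4,6-bis(methoxymethoxy)-3,5-bis(3-methylbut-2-en-1-yl)benzoic acid
Conditions: (NH4)2Ce(NO3)6 (2.2 equiv), MeCN/H2O 2:1, 0 °C, 10 min
Reagents that add atoms: water, O
Why: Oxidative demethylation of a 4-methoxyphenol by two equivalents of tetravalent cerium: the phenoxonium ion is captured by water at the methoxy-bearing carbon and loses methanol to give the quinone; the reaction is fast at 0 °C, so prenyl double bonds and acetals should survive.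

Step 12
Reactants: 19 rac-2-{[2,2-dimethyl-5,8-dioxo-4-(triisopropylsilyloxy)-3,4,5,8-tetrahydro-2H-chromen-6-yl]oxy}-4,6-bis(methoxymethoxy)-3,5-bis(3-methylbut-2-en-1-yl)benzoic acid
Product: 21 rac-3,4-dihydro-4-(triisopropylsilyloxy)garcinisidone E bis(methoxymethyl) ether (depsidone with both ring A hydroxyls as methoxymethyl ethers, free ring B hydroxyl, saturated pyran bearing the silyloxy group at C-4), via hydroquinone acid 20 (not isolated)
Conditions: Na2S2O4, EtOAc/H2O, rt; then EDC·HCl (1.5 equiv), DMAP (0.2 equiv), CH2Cl2 (2 mM), 0 °C → rt, argon
Reagents that add atoms: none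
Why: Dithionite reduction gives the hydroquinone, and carbodiimide activation (Steglich-type lactonisation, the standard depsidone ring closure) lets the only hydroxyl within reach, the one ortho to the diaryl ether, close the seven-membered ring by 7-exo-trig acyl substitution; high dilution should suppress intermolecular acylation of the para hydroxyl.

Step 13
Reactants: 21 rac-3,4-dihydro-4-(triisopropylsilyloxy)garcinisidone E bis(methoxymethyl) ether
Product: 23 garcinisidone E bis(methoxymethyl) ether (both ring A hydroxyls protected), via chromanol 22 (not isolated)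
Conditions: HF·pyridine, THF, 0 °C → rt; then PPTS (0.2 equiv), toluene, 80 °C
Reagents that add atoms: none
Why: Fluoride cleaves the secondary silyl ether without a base that could open the aryl ester, and the benzylic chroman-4-ol, whose cation is stabilised by the ring oxygen, loses water under mild acid (E1) to give the conjugated 2H-chromene; the only stereocentre disappears here.

Step 14
Reactants: 23 garcinisidone E bis(methoxymethyl) ether
Product: 24 garcinisidone E
Conditions: HCl (1 M in MeOH), 0 °C → rt
Reagents that add atoms: none
Why: Acid-catalysed acetal exchange of the two aryl methoxymethyl ethers with methanol gives the phenols and dimethoxymethane; dilute acid at room temperature is used because the freed ortho-prenyl phenols cyclise to chromans under stronger acid.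

## Compound list

1 | 2,2-dimethyl-2,3-dihydro-4H-pyran-4-one | CC1(C)CC(=O)C=CO1 | starting material
2 | rac-2,2-dimethyl-3,4-dihydro-2H-pyran-4-ol | CC1(C)CC(O)C=CO1 | intermediate
3 | rac-[(2,2-dimethyl-3,4-dihydro-2H-pyran-4-yl)oxy]triisopropylsilane | CC1(C)CC(O[Si](C(C)C)(C(C)C)C(C)C)C=CO1 | intermediate
4 | Cr(CO)6, hexacarbonylchromium | O=C=[Cr](=C=O)(=C=O)(=C=O)(=C=O)=C=O | starting material
5 | rac-[2,2-dimethyl-4-(triisopropylsilyloxy)-3,4-dihydro-2H-pyran-6-yl]lithium (not isolated) | [Li]C1=CC(O[Si](C(C)C)(C(C)C)C(C)C)CC(C)(C)O1 | intermediate
6 | rac-lithium pentacarbonyl{[2,2-dimethyl-4-(triisopropylsilyloxy)-3,4-dihydro-2H-pyran-6-yl]carbonyl}chromate (not isolated) | [Li+].[O-]C(=[Cr](=C=O)(=C=O)(=C=O)(=C=O)=C=O)C1=CC(O[Si](C(C)C)(C(C)C)C(C)C)CC(C)(C)O1 | intermediate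
7 | rac-pentacarbonyl{methoxy[2,2-dimethyl-4-(triisopropylsilyloxy)-3,4-dihydro-2H-pyran-6-yl]carbene}chromium | COC(=[Cr](=C=O)(=C=O)(=C=O)(=C=O)=C=O)C1=CC(O[Si](C(C)C)(C(C)C)C(C)C)CC(C)(C)O1 | intermediate
8 | methyl 2,4,6-trihydroxybenzoate | COC(=O)c1c(O)cc(O)cc1O | starting material
9 | prenyl bromide (1-bromo-3-methylbut-2-ene) | CC(C)=CCBr | starting material
10 | methyl 2,4,6-trihydroxy-3,5-bis(3-methylbut-2-en-1-yl)benzoate | COC(=O)c1c(O)c(CC=C(C)C)c(O)c(CC=C(C)C)c1O | intermediate
11 | methyl 2,6-dihydroxy-4-(methoxymethoxy)-3,5-bis(3-methylbut-2-en-1-yl)benzoate | COC(=O)c1c(O)c(CC=C(C)C)c(OCOC)c(CC=C(C)C)c1O | intermediate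
12 | methyl 2-{[(E)-1,2-dichloroethenyl]oxy}-6-hydroxy-4-(methoxymethoxy)-3,5-bis(3-methylbut-2-en-1-yl)benzoate | COC(=O)c1c(O/C(Cl)=C\Cl)c(CC=C(C)C)c(OCOC)c(CC=C(C)C)c1O | intermediate
13 | methyl 2-[(chloroethynyl)oxy]-6-hydroxy-4-(methoxymethoxy)-3,5-bis(3-methylbut-2-en-1-yl)benzoate (present as its lithium phenoxide, not isolated) | COC(=O)c1c(OC#CCl)c(CC=C(C)C)c(OCOC)c(CC=C(C)C)c1O | intermediate
14 | methyl 2-(ethynyloxy)-6-hydroxy-4-(methoxymethoxy)-3,5-bis(3-methylbut-2-en-1-yl)benzoate | COC(=O)c1c(OC#C)c(CC=C(C)C)c(OCOC)c(CC=C(C)C)c1O | intermediate
15 | methyl 2-(ethynyloxy)-4,6-bis(methoxymethoxy)-3,5-bis(3-methylbut-2-en-1-yl)benzoate | COC(=O)c1c(OC#C)c(CC=C(C)C)c(OCOC)c(CC=C(C)C)c1OCOC | intermediate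
16 | rac-tricarbonylchromium complex of 17, η6-bound through ring B (not isolated; arene and Cr(CO)3 written as two parts) | COC(=O)c1c(OCOC)c(CC=C(C)C)c(OCOC)c(CC=C(C)C)c1Oc1cc(OC)c2OC(C)(C)CC(O[Si](C(C)C)(C(C)C)C(C)C)c2c1O.O=C=[Cr](=C=O)=C=O | intermediate
17 | rac-methyl 2-{[5-hydroxy-8-methoxy-2,2-dimethyl-4-(triisopropylsilyloxy)chroman-6-yl]oxy}-4,6-bis(methoxymethoxy)-3,5-bis(3-methylbut-2-en-1-yl)benzoate | COC(=O)c1c(OCOC)c(CC=C(C)C)c(OCOC)c(CC=C(C)C)c1Oc1cc(OC)c2OC(C)(C)CC(O[Si](C(C)C)(C(C)C)C(C)C)c2c1O | intermediate
18 | rac-2-{[5-hydroxy-8-methoxy-2,2-dimethyl-4-(triisopropylsilyloxy)chroman-6-yl]oxy}-4,6-bis(methoxymethoxy)-3,5-bis(3-methylbut-2-en-1-yl)benzoic acid | OC(=O)c1c(OCOC)c(CC=C(C)C)c(OCOC)c(CC=C(C)C)c1Oc1cc(OC)c2OC(C)(C)CC(O[Si](C(C)C)(C(C)C)C(C)C)c2c1O | intermediate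
19 | rac-2-{[2,2-dimethyl-5,8-dioxo-4-(triisopropylsilyloxy)-3,4,5,8-tetrahydro-2H-chromen-6-yl]oxy}-4,6-bis(methoxymethoxy)-3,5-bis(3-methylbut-2-en-1-yl)benzoic acid | OC(=O)c1c(OCOC)c(CC=C(C)C)c(OCOC)c(CC=C(C)C)c1OC1=CC(=O)C2=C(C1=O)C(O[Si](C(C)C)(C(C)C)C(C)C)CC(C)(C)O2 | intermediate
20 | rac-2-{[5,8-dihydroxy-2,2-dimethyl-4-(triisopropylsilyloxy)chroman-6-yl]oxy}-4,6-bis(methoxymethoxy)-3,5-bis(3-methylbut-2-en-1-yl)benzoic acid (not isolated) | OC(=O)c1c(OCOC)c(CC=C(C)C)c(OCOC)c(CC=C(C)C)c1Oc1cc(O)c2OC(C)(C)CC(O[Si](C(C)C)(C(C)C)C(C)C)c2c1O | intermediate
21 | rac-3,4-dihydro-4-(triisopropylsilyloxy)garcinisidone E bis(methoxymethyl) ether | CC(C)=CCc1c(OCOC)c(CC=C(C)C)c2c(c1OCOC)C(=O)Oc1c(cc(O)c3c1C(O[Si](C(C)C)(C(C)C)C(C)C)CC(C)(C)O3)O2 | intermediate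
22 | rac-3,4-dihydro-4-hydroxygarcinisidone E bis(methoxymethyl) ether (not isolated) | CC(C)=CCc1c(OCOC)c(CC=C(C)C)c2c(c1OCOC)C(=O)Oc1c(cc(O)c3c1C(O)CC(C)(C)O3)O2 | intermediate
23 | garcinisidone E bis(methoxymethyl) ether (both ring A hydroxyls protected) | CC(C)=CCc1c(OCOC)c(CC=C(C)C)c2c(c1OCOC)C(=O)Oc1c(cc(O)c3c1C=CC(C)(C)O3)O2 | intermediate
24 | garcinisidone E | CC(C)=CCc1c(O)c(CC=C(C)C)c2c(c1O)C(=O)Oc1c(cc(O)c3c1C=CC(C)(C)O3)O2 | target

## Step count and risk assessment

Total: 14 steps (3 for the carbene, 5 for the ring A alkyne, the key step, 5 after it). Longest linear sequence: 11 steps (steps 4 to 14, from 8).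

**Step 9 (key step).** The aryloxy-stabilised dienylcarbene formed by insertion may be slow to lose CO. It may then decay by other paths instead of CO insertion and electrocyclisation: cyclisation without CO, cyclobutenone or furan formation, or cyclopropanation of the neighbouring prenyl double bond. The alkynyl ether may also be consumed by oligomerisation before it meets the carbene.

The fallback forms the ether bond after the ring, by known reactions only. It sets out from 7 and 11 and returns at 20.
- Carbene 7 is benzannulated with 2-ethynyl-4,4,5,5-tetramethyl-1,3,2-dioxaborolane, a member of the alkynylboronate class for which this benzannulation is established; the boryl group takes the place beside the phenol, giving the ring B boronate F1.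
- Ipso-bromination with N-bromosuccinimide gives the bromophenol F2, and (NH4)2Ce(NO3)6 oxidises it to the bromoquinone F3.
- In parallel 11 is methoxymethylated once more (MOMCl, K2CO3, acetone) to the ring A phenol F4.
- The potassium salt of F4 displaces bromide from F3 by addition–elimination (K2CO3, DMF), at the quinone carbon that is both halogen-bearing and the more electrophilic, to give the aryloxyquinone ester F5.
- Na2S2O4 reduces F5 to the hydroquinone ester F6, and n-PrSLi cleaves the methyl ester to give 20, which is lactonised as in step 12.

**Step 7.** Addition of butyllithium to the ester, or ester-assisted displacement of an ortho oxygen substituent, may compete with deprotonation and halogen–metal exchange if the phenoxide does not deactivate the ester enough. Hydration of the alkynyl ether on protonation is a second risk.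

The fallback takes the ester out of the organolithium step. It sets out from 12 and returns at 14.
- LiI in hot pyridine cleaves the methyl ester at the methyl carbon to give the dichlorovinyl ether acid F7.
- LiN(SiMe3)2 (2.1 equiv) and then n-BuLi (2.2 equiv) at −78 °C act on the carboxylate–phenoxide dianion, which is inert to addition. The sequence passes through the chloroethynyl ether acid F8 and gives the lithiated alkynyl ether.
- Two equivalents of acetic acid protonate the acetylide and the phenoxide but not the carboxylate, leaving the lithium carboxylate F9, so the free acid is never set beside the alkynyl ether.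
- Methyl iodide in DMF alkylates the carboxylate of F9 to give 14.

**Step 12.** The electron-rich hydroquinone may be reoxidised by air. Acyl transfer to the hindered, twisted carboxyl may be slow enough for intermolecular esterification to compete.

The fallback separates activation from ring closure. It sets out from 19 and returns at 21.
- Quinone acid 19, which has no nucleophilic hydroxyl, is converted with pentafluorophenol and a carbodiimide into the quinone pentafluorophenyl ester F10.
- Na2S2O4 reduction in the presence of NaHCO3 gives the hydroquinone active ester F11, which should close to 21 as soon as it forms.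

**Step 14.** The freed hydroxyls may cyclise onto the neighbouring prenyl double bonds, and methanol may add to the chromene double bond, before both acetals are gone.

The fallback replaces protic solvolysis by silyl exchange without free acid. It sets out from 23 and returns at 24.
- Me3SiOSO2CF3 buffered with 2,2′-bipyridyl converts the aryl methoxymethyl ethers (and the free phenol) into the tris(trimethylsilyl) ether F12.
- Water hydrolyses F12 to 24 at neutral pH.

**Step 4.** Over-alkylation with dearomatisation (a third prenyl group on an already substituted carbon) and O-alkylation may leave the diprenyl compound as a minor product.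

The fallback changes from phenoxide alkylation to electrophilic aromatic substitution. It sets out from 8 and returns at 10. 2-Methylbut-3-en-2-ol and BF3·OEt2 in dioxane give Friedel–Crafts prenylation of the neutral phenol, with no new intermediate.

## Further compounds

F1 | step 9 | rac-8-methoxy-2,2-dimethyl-6-(4,4,5,5-tetramethyl-1,3,2-dioxaborolan-2-yl)-4-(triisopropylsilyloxy)chroman-5-ol | COc1cc(B2OC(C)(C)C(C)(C)O2)c(O)c2c1OC(C)(C)CC2O[Si](C(C)C)(C(C)C)C(C)C
F2 | step 9 | rac-6-bromo-8-methoxy-2,2-dimethyl-4-(triisopropylsilyloxy)chroman-5-ol | COc1cc(Br)c(O)c2c1OC(C)(C)CC2O[Si](C(C)C)(C(C)C)C(C)C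
F3 | step 9 | rac-6-bromo-2,2-dimethyl-4-(triisopropylsilyloxy)-3,4-dihydro-2H-chromene-5,8-dione | O=C1C=C(Br)C(=O)C2=C1OC(C)(C)CC2O[Si](C(C)C)(C(C)C)C(C)C
F4 | step 9 | methyl 2-hydroxy-4,6-bis(methoxymethoxy)-3,5-bis(3-methylbut-2-en-1-yl)benzoate | COC(=O)c1c(O)c(CC=C(C)C)c(OCOC)c(CC=C(C)C)c1OCOC
F5 | step 9 | rac-methyl 2-{[2,2-dimethyl-5,8-dioxo-4-(triisopropylsilyloxy)-3,4,5,8-tetrahydro-2H-chromen-6-yl]oxy}-4,6-bis(methoxymethoxy)-3,5-bis(3-methylbut-2-en-1-yl)benzoate | COC(=O)c1c(OCOC)c(CC=C(C)C)c(OCOC)c(CC=C(C)C)c1OC1=CC(=O)C2=C(C1=O)C(O[Si](C(C)C)(C(C)C)C(C)C)CC(C)(C)O2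
F6 | step 9 | rac-methyl 2-{[5,8-dihydroxy-2,2-dimethyl-4-(triisopropylsilyloxy)chroman-6-yl]oxy}-4,6-bis(methoxymethoxy)-3,5-bis(3-methylbut-2-en-1-yl)benzoate | COC(=O)c1c(OCOC)c(CC=C(C)C)c(OCOC)c(CC=C(C)C)c1Oc1cc(O)c2OC(C)(C)CC(O[Si](C(C)C)(C(C)C)C(C)C)c2c1O
F7 | step 7 | 2-{[(E)-1,2-dichloroethenyl]oxy}-6-hydroxy-4-(methoxymethoxy)-3,5-bis(3-methylbut-2-en-1-yl)benzoic acid | OC(=O)c1c(O/C(Cl)=C\Cl)c(CC=C(C)C)c(OCOC)c(CC=C(C)C)c1O
F8 | step 7 | 2-[(chloroethynyl)oxy]-6-hydroxy-4-(methoxymethoxy)-3,5-bis(3-methylbut-2-en-1-yl)benzoic acid (present as its dilithium salt) | OC(=O)c1c(OC#CCl)c(CC=C(C)C)c(OCOC)c(CC=C(C)C)c1O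
F9 | step 7 | lithium 2-(ethynyloxy)-6-hydroxy-4-(methoxymethoxy)-3,5-bis(3-methylbut-2-en-1-yl)benzoate | [Li+].[O-]C(=O)c1c(OC#C)c(CC=C(C)C)c(OCOC)c(CC=C(C)C)c1O
F10 | step 12 | rac-pentafluorophenyl 2-{[2,2-dimethyl-5,8-dioxo-4-(triisopropylsilyloxy)-3,4,5,8-tetrahydro-2H-chromen-6-yl]oxy}-4,6-bis(methoxymethoxy)-3,5-bis(3-methylbut-2-en-1-yl)benzoate | O=C(Oc1c(F)c(F)c(F)c(F)c1F)c1c(OCOC)c(CC=C(C)C)c(OCOC)c(CC=C(C)C)c1OC1=CC(=O)C2=C(C1=O)C(O[Si](C(C)C)(C(C)C)C(C)C)CC(C)(C)O2
F11 | step 12 | rac-pentafluorophenyl 2-{[5,8-dihydroxy-2,2-dimethyl-4-(triisopropylsilyloxy)chroman-6-yl]oxy}-4,6-bis(methoxymethoxy)-3,5-bis(3-methylbut-2-en-1-yl)benzoate | O=C(Oc1c(F)c(F)c(F)c(F)c1F)c1c(OCOC)c(CC=C(C)C)c(OCOC)c(CC=C(C)C)c1Oc1cc(O)c2OC(C)(C)CC(O[Si](C(C)C)(C(C)C)C(C)C)c2c1O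
F12 | step 14 | garcinisidone E tris(trimethylsilyl) ether | CC(C)=CCc1c(O[Si](C)(C)C)c(CC=C(C)C)c2c(c1O[Si](C)(C)C)C(=O)Oc1c(cc(O[Si](C)(C)C)c3c1C=CC(C)(C)O3)O2
F0 | step 4 | none | none
A1 | alternative 1 | depsidone bis(allyl ether) with both ring A carbons unsubstituted | c1c(OCC=C)cc2c(c1OCC=C)C(=O)Oc1c(cc(O)c3c1C=CC(C)(C)O3)O2
A2 | alternative 1 | diallyl analogue of garcinisidone E | C=CCc1c(O)c(CC=C)c2c(c1O)C(=O)Oc1c(cc(O)c3c1C=CC(C)(C)O3)O2
A3 | alternative 2 | protected pyranoxanthone (two allyl carbonates, one allyl ether) | CC(C)=CCc1c(OC(=O)OCC=C)c(CC=C(C)C)c2c(c1OC(=O)OCC=C)C(=O)c1c(cc(OCC=C)c3c1C=CC(C)(C)O3)O2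
A4 | alternative 2 | protected garcinisidone E (two allyl carbonates, one allyl ether) | CC(C)=CCc1c(OC(=O)OCC=C)c(CC=C(C)C)c2c(c1OC(=O)OCC=C)C(=O)Oc1c(cc(OCC=C)c3c1C=CC(C)(C)O3)O2
A5 | alternative 3 | 2,4-diprenyl 1-methoxy-1,3-bis(trimethylsilyloxy)butadiene | COC(O[Si](C)(C)C)=C(CC=C(C)C)C(O[Si](C)(C)C)=CCC=C(C)C
A6 | alternative 3 | methyl 3-(ring B aryloxy)propiolate (two allyl ethers on ring B) | COC(=O)C#COc1cc(OCC=C)c2OC(C)(C)C=Cc2c1OCC=C
A7 | alternative 3 | diaryl ether methyl ester with free ring A hydroxyls (two allyl ethers on ring B) | COC(=O)c1c(O)c(CC=C(C)C)c(O)c(CC=C(C)C)c1Oc1cc(OCC=C)c2OC(C)(C)C=Cc2c1OCC=C
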